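## Retrosynthetic overview

- **Feature.** In the 3(2H)-furanone ring (O, C3, C2, C1, C10), C3 is a carboxyl-level carbon that carries the oxygen of C10, and its partner C2 is the alpha carbon of the C1 ketone. Cutting C2=C3 as a Wittig olefination of an ester carbonyl opens the furanone and the ten-membered carbocycle (C1–C10) together. What remains is a nine-membered Z-enoate lactone (O, C3–C10) with a keto-phosphorane (C1, C2) on C10.
- **Lactone.** It is closed at C4=C5 by intramolecular Horner–Wadsworth–Emmons reaction of a C10-O-phosphonoacyl C5-aldehyde. The ester bond to the tertiary C10–OH is made earlier, intermolecularly.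
- **Fragment union.** C7–C8 comes from an indium Barbier union of a 2-(bromomethyl)enoate (C5–C7, C11–C13) with a citramalate aldehyde (C8–C10, C1, C14). C6 and C10 are chiral-pool centres; C7 and C8 arise in the union.
- **Ring order.** Nine-membered lactone (step 17), then furanone and carbocycle in one event (step 20), then the alpha-methylene-gamma-lactone C6–O–C12 (step 21).

Key step: step 20

Remark on the chemistry (numbering): C1 ketone, C2=C3, oxygen bridge C3–O–C10, C4=C5 with C15 on C4, lactone C6–O–C12, C11=C13 on C7, ester carbinol C8, C9, methyl C14 on C10. The spatial arrangement at C6, C7, C8 and C10 stays fixed after step 10; CIP letters change only with substituent priorities. TES = triethylsilyl, TBDPS = tert-butyldiphenylsilyl.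

Remark on the chemistry (C12): C12 stays at the carboxyl level as a tert-butyl ester from step 1 to step 21. A hydride reduction after the union could not spare the C1 carboxyl derivative. A tert-butyl ester cannot lactonise onto free C8–OH or C6–OH, and one acid treatment at the end converts it into the lactone.

## Route

Step 1
Reactants: 1 (R)-2,3-O-isopropylideneglyceraldehyde; 2 tert-butyl acrylate
Product: 3 Morita–Baylis–Hillman adduct (carbinol epimers)
Conditions: DABCO (1 equiv), 1,4-dioxane/H2O 1:1, rt
Reagents that add atoms: none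
Why: Morita–Baylis–Hillman reaction, in which the DABCO–acrylate zwitterion adds to the aldehyde; the new carbinol centre may form as a mixture because it becomes sp2 in step 2, C6 is carried over from 1, and the tert-butyl ester withstands the aqueous base.

Step 2
Reactants: 3 Morita–Baylis–Hillman adduct
Product: 4 (Z)-2-(bromomethyl)enoate
Conditions: NBS, Me2S, CH2Cl2, 0 °C to rt
Reagents that add atoms: N-bromosuccinimide, O=C1CCC(=O)N1Br
Why: Bromination with allylic transposition (SN2' attack of bromide on the alkoxysulfonium salt) runs without free acid, so the acetonide survives, and it should give the conjugated trisubstituted enoate with the dioxolane trans to the ester, the sterically preferred geometry.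

Step 3
Reactants: 5 (S)-citramalic acid
Product: 6 dioxolanone acid
Conditions: Me2C(OMe)2, TsOH·H2O (cat.), acetone, rt
Reagents that add atoms: 2,2-dimethoxypropane, COC(C)(C)OC
Why: Acid-catalysed transacetalisation binds the tertiary hydroxyl and the adjacent carboxyl as a five-membered dioxolanone, which differentiates the two carboxyls and leaves the quaternary centre (C10) untouched.

Step 4
Reactants: 6 dioxolanone acid
Product: 7 S-ethyl thioester
Conditions: EtSH, DCC, DMAP (cat.), CH2Cl2, 0 °C to rt
Reagents that add atoms: ethanethiol, CCS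
Why: Steglich-type carbodiimide coupling with a thiol converts the free carboxyl (C8) into a thioester under conditions to which the dioxolanone is inert.

Step 5
Reactants: 7 S-ethyl thioester
Product: 8 dioxolanone aldehyde
Conditions: Et3SiH, 10% Pd/C, acetone, rt
Reagents that add atoms: none
Why: Fukuyama reduction (insertion of palladium into the C–S bond, then hydride transfer from the silane) stops at the aldehyde and avoids the free gamma-hydroxy stage at which a borane route would translactonise.

Step 6
Reactants: 9 tert-butyl diethylphosphonoacetate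
Product: 10 benzyloxymethylated phosphonoacetate (racemic)
Conditions: NaH, THF, 0 °C; BnOCH2Cl, 0 °C to rt
Reagents that add atoms: benzyl chloromethyl ether, ClCOCc1ccccc1
Why: SN2 alkylation of the stabilised phosphonoacetate anion with a reactive chloromethyl ether installs C15 with its oxygen, and the product is racemic at C4, which later becomes sp2.

Step 7
Reactants: 10 benzyloxymethylated phosphonoacetate
Product: 11 beta-hydroxy phosphonoacetate
Conditions: H2 (1 atm), 10% Pd/C, EtOH, rt
Reagents that add atoms: none
Why: Catalytic hydrogenolysis of the benzyl ether is neutral, so neither retro-aldol loss of formaldehyde nor elimination from the beta-hydroxy phosphonate is triggered.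

Step 8
Reactants: 11 beta-hydroxy phosphonoacetate
Product: 12 TBDPS ether
Conditions: TBDPSCl, imidazole, DMF, 0 °C to rt
Reagents that add atoms: tert-butyl(chloro)diphenylsilane, CC(C)(C)[Si](Cl)(c1ccccc1)c1ccccc1
Why: Imidazole-mediated silylation of a primary alcohol gives an ether that should outlast every acidic, basic and thermal step up to the last one.

Step 9
Reactants: 12 TBDPS ether
Product: 13 phosphono acid
Conditions: TFA/CH2Cl2 1:3, 0 °C to rt
Reagents that add atoms: none
Why: Acidolysis of the tert-butyl ester (E1 loss of isobutene) frees the acid, while a primary TBDPS ether and the diethyl phosphonate tolerate trifluoroacetic acid.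

Step 10
Reactants: 4 (Z)-2-(bromomethyl)enoate; 8 dioxolanone aldehyde
Product: 15 coupled homoallylic alcohol (6S,7R,8R,10S), via allylindium dibromide 14 (not isolated)
Conditions: In powder, THF/H2O 1:1, rt
Reagents that add atoms: indium, [In] (held only in 14)
Why: Indium Barbier allylation, in which 14 has its dioxolane cis to CH2In (Z-crotyl type, fixed by the trans ester) and reacts at its gamma carbon C7 through a chair Zimmerman–Traxler transition state to give the syn C7/C8 relation, while the aldehyde should approach the C7 face anti to the C6–O bond in the conformer with C6–H eclipsing the alkene (allylic 1,3-strain), which together set 7R and 8R; water protonates the C8 alkoxide before it can attack the dioxolanone, and the tert-butyl ester cannot lactonise.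

Step 11
Reactants: 15 coupled homoallylic alcohol
Product: 16 C8 isovalerate
Conditions: isovaleric anhydride, Et3N, DMAP (cat.), CH2Cl2, 0 °C, on freshly prepared 15
Reagents that add atoms: 3-methylbutanoic anhydride, CC(C)CC(=O)OC(=O)CC(C)C
Why: DMAP-catalysed acylation of the only hydroxyl should outrun intramolecular attack of C8–OH on the dioxolanone and installs the ester of the target with retention at C8.

Step 12
Reactants: 16 C8 isovalerate
Product: 17 C10 hydroxy C1 allyl ester
Conditions: allyl alcohol, K2CO3 (0.3 equiv), 0 °C
Reagents that add atoms: allyl alcohol, C=CCO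
Why: Base-catalysed alcoholysis (transesterification) picks the dioxolanone carbonyl C1, a five-membered acylal-type lactone whose hemiketal leaving group collapses to acetone, ahead of the hindered isovalerate and the tert-butyl ester, and so frees C10–OH and places an orthogonal allyl ester on C1 in one operation.

Step 13
Reactants: 17 C10 hydroxy C1 allyl ester; 13 phosphono acid
Product: 18 C10-O-phosphonoacyl ester (C4 epimers)
Conditions: DCC, DMAP, CH2Cl2, rt
Reagents that add atoms: none
Why: Steglich esterification of phosphonoacetic acids runs through a phosphonoketene or acylpyridinium species that acylates even tertiary alpha-hydroxy esters, the usual prelude to intramolecular olefination, and the C4 epimers are of no consequence.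

Step 14
Reactants: 18 C10-O-phosphonoacyl ester
Product: 19 C5,C6-diol
Conditions: AcOH/H2O 4:1, 40 °C
Reagents that add atoms: none
Why: Mild acetal hydrolysis removes the terminal acetonide, while the tert-butyl, allyl and isovalerate esters, the phosphonate and the TBDPS ether tolerate warm aqueous acetic acid, and the tert-butyl ester blocks lactonisation of the freed C6–OH.

Step 15
Reactants: 19 C5,C6-diol
Product: 20 C5,C6-bis-TES ether
Conditions: TESOTf, 2,6-lutidine, CH2Cl2, −78 °C
Reagents that add atoms: triethylsilyl trifluoromethanesulfonate, CC[Si](CC)(CC)OS(=O)(=O)C(F)(F)F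
Why: Silylation with a silyl triflate and lutidine is complete within minutes at low temperature, which forestalls C8-to-C6 acyl migration and is too cold and short to attack the tert-butyl ester.

Step 16
Reactants: 20 C5,C6-bis-TES ether
Product: 21 C5 aldehyde
Conditions: (COCl)2, DMSO, CH2Cl2, −78 to −40 °C; Et3N, −78 to 0 °C
Reagents that add atoms: none
Why: Swern oxidation applied directly to a bis-TES ether is known to desilylate and oxidise only the primary ether, because the chlorosulfonium salt reaches the unhindered oxygen alone, and it gives the C5 aldehyde with C6–OTES in place.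

Step 17
Reactants: 21 C5 aldehyde
Product: 22 nine-membered Z-enoate lactone with C1 allyl ester
Conditions: LiCl, DBU, MeCN, slow addition (final about 1 mM), rt
Reagents that add atoms: none
Why: Intramolecular Horner–Wadsworth–Emmons olefination under Masamune–Roush conditions at high dilution forms C4=C5 and the nine-membered lactone, in which only the Z alkene (C3 cis to C6) is geometrically attainable, while the mild amine base limits epimerisation at C6 and loss of silanolate from the phosphonate anion.

Step 18
Reactants: 22 nine-membered lactone allyl ester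
Product: 23 lactone C1 acid
Conditions: Pd(PPh3)4 (cat.), PhNHMe, THF, rt
Reagents that add atoms: none
Why: Tsuji–Trost deallylation with zerovalent palladium and a weakly basic aniline as allyl acceptor is neutral and touches neither the other esters, none of which is allylic, nor the silyl ethers or the acrylate.

Step 19
Reactants: 23 lactone C1 acid
Product: 25 keto-phosphorane (key-step precursor), via acid chloride 24 (not isolated)
Conditions: Me2C=C(Cl)NMe2, CH2Cl2, 0 °C, evaporate; Ph3P=CH2 (2 equiv, from MePPh3Br and NaN(SiMe3)2) added dropwise, THF, −78 °C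
Reagents that add atoms: 1-chloro-N,N,2-trimethylprop-1-en-1-amine, CC(C)=C(Cl)N(C)C (chlorine of 24 only); methylenetriphenylphosphorane, C=P(c1ccccc1)(c1ccccc1)c1ccccc1
Why: C-acylation of a non-stabilised ylide by an acid chloride followed by transylidation with the second equivalent is the standard entry to acylmethylene phosphoranes, the neutral chloroenamine spares the TES ether, quaternary C10 excludes ketene formation, and slow addition at −78 °C keeps free ylide away from the esters and the acrylate.

Step 20
Reactants: 25 keto-phosphorane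
Product: 26 furanone-bridged ten-membered carbocycle
Conditions: toluene (about 5 mM), 110 °C
Reagents that add atoms: none
Why: Proposed new method: on heating, the nucleophilic ylide carbon C2 attacks the lactone carbonyl C3, the zwitterionic adduct closes to an oxaphosphetane and cycloreversion expels Ph3PO to leave the enol-ether double bond C2=C3; the nearest known reaction type is the intramolecular Wittig olefination of ester carbonyls by stabilised ylides, which converts open-chain alpha-acyloxy ketone ylides into 3(2H)-furanones and the ester analogues into tetronates, but it has not been run on a lactone so as to contract the ring. The furanone (O, C3, C2, C1, C10) closes in the 5-exo-trig mode, helped by the geminal placement of ylide arm and acyloxy group on quaternary C10, and the ten-membered carbocycle (C1–C10) is completed by the very same bond as a transannular event, since the chain C3–C10 is already tied up in the nine-membered ring and no end-to-end encounter is required. The step creates no stereocentre, and C6, C7, C8 and non-enolisable C10 are only onlookers. It needs site selectivity among three ester carbonyls, which the substrate provides because only C3 can be reached through a five-membered transition state (isovalerate: seven, tert-butyl ester: eight) and because a nine-membered lactone cannot relax fully into the stabilised Z-ester conformation and is therefore the most electrophilic of the three. Release of the C10 alkoxide from the tetrahedral adduct (O-to-C acyl transfer) should be reversible, as the alkoxide stays beside C3, whereas loss of Ph3PO is not, so both channels should drain into 26. The medium is neutral and aprotic, so the ring-held Z alkene C4=C5, the isovalerate, the acrylate and both silyl ethers should pass unchanged.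

Step 21
Reactants: 26 furanone-bridged carbocycle
Product: 28 C15-O-TBDPS lactone, via hydroxy acid 27 (not isolated)
Conditions: TFA/CH2Cl2 1:4, 0 °C to rt
Reagents that add atoms: none
Why: Trifluoroacetic acid cleaves the C6 TES ether and the tert-butyl ester (E1), and the resulting gamma-hydroxy acid 27 should lactonise spontaneously to the trans-fused alpha-methylene-gamma-butyrolactone with retention at C6, whereas the vinylogous-ester furanone, the isovalerate and the TBDPS ether are acid-tolerant.

Step 22
Reactants: 28 C15-O-TBDPS lactone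
Product: 29 CNP0171896.1 (target)
Conditions: HF·pyridine, pyridine, THF, 0 °C to rt
Reagents that add atoms: none
Why: Fluoride-mediated desilylation with buffered HF·pyridine is essentially non-basic and therefore compatible with the alpha-methylene lactone, the isovalerate and the dienone.

## Compound list

1 | (R)-2,3-O-isopropylideneglyceraldehyde, (4R)-2,2-dimethyl-1,3-dioxolane-4-carbaldehyde | O=C[C@H]1COC(C)(C)O1 | starting material
2 | tert-butyl acrylate | C=CC(=O)OC(C)(C)C | starting material
3 | tert-butyl 2-{[(4R)-2,2-dimethyl-1,3-dioxolan-4-yl](hydroxy)methyl}prop-2-enoate, both carbinol epimers | C=C(C(=O)OC(C)(C)C)C(O)[C@H]1COC(C)(C)O1 | intermediate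
4 | tert-butyl (Z)-2-(bromomethyl)-3-[(4S)-2,2-dimethyl-1,3-dioxolan-4-yl]prop-2-enoate | BrC/C(C(=O)OC(C)(C)C)=C\[C@H]1COC(C)(C)O1 | intermediate
5 | (S)-citramalic acid, (2S)-2-hydroxy-2-methylbutanedioic acid | C[C@](O)(CC(=O)O)C(=O)O | starting material
6 | 2-[(4S)-2,2,4-trimethyl-5-oxo-1,3-dioxolan-4-yl]acetic acid | C[C@@]1(CC(=O)O)OC(C)(C)OC1=O | intermediate
7 | S-ethyl 2-[(4S)-2,2,4-trimethyl-5-oxo-1,3-dioxolan-4-yl]ethanethioate | C[C@@]1(CC(=O)SCC)OC(C)(C)OC1=O | intermediate
8 | 2-[(4S)-2,2,4-trimethyl-5-oxo-1,3-dioxolan-4-yl]acetaldehyde | C[C@@]1(CC=O)OC(C)(C)OC1=O | intermediate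
9 | tert-butyl 2-(diethoxyphosphoryl)acetate | CCOP(=O)(CC(=O)OC(C)(C)C)OCC | starting material
10 | tert-butyl 3-(benzyloxy)-2-(diethoxyphosphoryl)propanoate, racemic | CCOP(=O)(OCC)C(COCc1ccccc1)C(=O)OC(C)(C)C | intermediate
11 | tert-butyl 2-(diethoxyphosphoryl)-3-hydroxypropanoate, racemic | CCOP(=O)(OCC)C(CO)C(=O)OC(C)(C)C | intermediate
12 | tert-butyl 3-[(tert-butyldiphenylsilyl)oxy]-2-(diethoxyphosphoryl)propanoate, racemic | CCOP(=O)(OCC)C(CO[Si](c1ccccc1)(c1ccccc1)C(C)(C)C)C(=O)OC(C)(C)C | intermediate
13 | 3-[(tert-butyldiphenylsilyl)oxy]-2-(diethoxyphosphoryl)propanoic acid, racemic | CCOP(=O)(OCC)C(CO[Si](c1ccccc1)(c1ccccc1)C(C)(C)C)C(=O)O | intermediate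
14 | allylindium reagent from 4, drawn as the monoallylindium dibromide, dioxolane cis to CH2In | Br[In](Br)C/C(C(=O)OC(C)(C)C)=C\[C@H]1COC(C)(C)O1 | intermediate
15 | tert-butyl (3R,4R)-3-[(4S)-2,2-dimethyl-1,3-dioxolan-4-yl]-4-hydroxy-2-methylidene-5-[(4S)-2,2,4-trimethyl-5-oxo-1,3-dioxolan-4-yl]pentanoate (6S,7R,8R,10S) | C=C(C(=O)OC(C)(C)C)[C@@H]([C@H]1COC(C)(C)O1)[C@H](O)C[C@]1(C)OC(C)(C)OC1=O | intermediate
16 | 4-O-(3-methylbutanoyl) derivative of 15 (6S,7R,8R,10S) | C=C(C(=O)OC(C)(C)C)[C@@H]([C@H]1COC(C)(C)O1)[C@H](OC(=O)CC(C)C)C[C@]1(C)OC(C)(C)OC1=O | intermediate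
17 | 1-allyl 7-tert-butyl (2S,4R,5R)-5-[(4S)-2,2-dimethyl-1,3-dioxolan-4-yl]-2-hydroxy-2-methyl-6-methylidene-4-(3-methylbutanoyloxy)heptanedioate | C=C(C(=O)OC(C)(C)C)[C@@H]([C@H]1COC(C)(C)O1)[C@H](OC(=O)CC(C)C)C[C@](C)(O)C(=O)OCC=C | intermediate
18 | 17 acylated on the C10 oxygen with 13 (C3, C4, C15 installed; C4 epimers; 6S,7R,8R,10S) | C=C(C(=O)OC(C)(C)C)[C@@H]([C@H]1COC(C)(C)O1)[C@H](OC(=O)CC(C)C)C[C@](C)(OC(=O)C(CO[Si](c1ccccc1)(c1ccccc1)C(C)(C)C)P(=O)(OCC)OCC)C(=O)OCC=C | intermediate
19 | C5,C6-diol from 18 (6S,7S,8R,10S; the C7 letter changes by priority only) | C=C(C(=O)OC(C)(C)C)[C@@H]([C@H](O)CO)[C@H](OC(=O)CC(C)C)C[C@](C)(OC(=O)C(CO[Si](c1ccccc1)(c1ccccc1)C(C)(C)C)P(=O)(OCC)OCC)C(=O)OCC=C | intermediate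
20 | C5,C6-bis(triethylsilyl) ether of 19 (6S,7R,8R,10S) | C=C(C(=O)OC(C)(C)C)[C@@H]([C@H](O[Si](CC)(CC)CC)CO[Si](CC)(CC)CC)[C@H](OC(=O)CC(C)C)C[C@](C)(OC(=O)C(CO[Si](c1ccccc1)(c1ccccc1)C(C)(C)C)P(=O)(OCC)OCC)C(=O)OCC=C | intermediate
21 | C5 aldehyde with C6–OTES (6S,7R,8R,10S) | C=C(C(=O)OC(C)(C)C)[C@@H]([C@H](O[Si](CC)(CC)CC)C=O)[C@H](OC(=O)CC(C)C)C[C@](C)(OC(=O)C(CO[Si](c1ccccc1)(c1ccccc1)C(C)(C)C)P(=O)(OCC)OCC)C(=O)OCC=C | intermediate
22 | nine-membered Z-enoate lactone (ring O, C3–C10): C10 bears methyl and CO2allyl, C8 O-isovalerate, C7 C(=CH2)CO2tBu, C6 OTES, C4 CH2OTBDPS (6R,7R,8R,10S) | C=C(C(=O)OC(C)(C)C)[C@H]1[C@H](O[Si](CC)(CC)CC)/C=C(/CO[Si](c2ccccc2)(c2ccccc2)C(C)(C)C)C(=O)O[C@](C)(C(=O)OCC=C)C[C@H]1OC(=O)CC(C)C | intermediate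
23 | C1 carboxylic acid of lactone 22 | C=C(C(=O)OC(C)(C)C)[C@H]1[C@H](O[Si](CC)(CC)CC)/C=C(/CO[Si](c2ccccc2)(c2ccccc2)C(C)(C)C)C(=O)O[C@](C)(C(=O)O)C[C@H]1OC(=O)CC(C)C | intermediate
24 | C1 acid chloride of 23 | C=C(C(=O)OC(C)(C)C)[C@H]1[C@H](O[Si](CC)(CC)CC)/C=C(/CO[Si](c2ccccc2)(c2ccccc2)C(C)(C)C)C(=O)O[C@](C)(C(=O)Cl)C[C@H]1OC(=O)CC(C)C | intermediate
25 | nine-membered Z-enoate lactone keto-phosphorane, C10–C(=O)CH=PPh3 (6R,7R,8R,10S) | C=C(C(=O)OC(C)(C)C)[C@H]1[C@H](O[Si](CC)(CC)CC)/C=C(/CO[Si](c2ccccc2)(c2ccccc2)C(C)(C)C)C(=O)O[C@](C)(C(=O)C=P(c2ccccc2)(c2ccccc2)c2ccccc2)C[C@H]1OC(=O)CC(C)C | intermediate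
26 | furanone-bridged ten-membered carbocycle, gamma-lactone still open (C6 OTES, C12 CO2tBu, C15 OTBDPS; 6R,7R,8R,10S) | C=C(C(=O)OC(C)(C)C)[C@H]1[C@H](O[Si](CC)(CC)CC)/C=C(/CO[Si](c2ccccc2)(c2ccccc2)C(C)(C)C)C2=CC(=O)[C@](C)(C[C@H]1OC(=O)CC(C)C)O2 | intermediate
27 | C6 hydroxy C12 acid from 26 | C=C(C(=O)O)[C@H]1[C@H](O)/C=C(/CO[Si](c2ccccc2)(c2ccccc2)C(C)(C)C)C2=CC(=O)[C@](C)(C[C@H]1OC(=O)CC(C)C)O2 | intermediate
28 | 15-O-TBDPS ether of the target (6R,7R,8R,10S) | C=C1C(=O)O[C@@H]2/C=C(/CO[Si](c3ccccc3)(c3ccccc3)C(C)(C)C)C3=CC(=O)[C@](C)(C[C@@H](OC(=O)CC(C)C)[C@@H]12)O3 | intermediate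
29 | CNP0171896.1 (6R,7R,8R,10S; 4Z) | C=C1C(=O)O[C@@H]2/C=C(/CO)C3=CC(=O)[C@](C)(C[C@@H](OC(=O)CC(C)C)[C@@H]12)O3 | target

## Step count

- Total step count: 22.
- Longest linear sequence: 16 steps (steps 3–5 and 10–22, from 5).

## Steps most likely to fail

**1. Step 20 (key step).**
- What may go wrong: the keto-stabilised ylide may add too slowly to the conjugated lactone carbonyl. The tetrahedral adduct may release the C10 alkoxide and come to rest, after O-to-C acyl transfer, as an unreactive diacyl ylide. Long heating may also wear down the C6 silyl ether, after which C6–OH would capture C3 as a butenolide.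
- Fallback (known reactions only, phosphorus-free): it sets out from acid chloride 24, made from 23 as in step 19. Me2CuLi (Et2O, −78 °C) should give the methyl ketone F1. LiN(SiMe3)2 (THF, −78 °C) deprotonates its only enolisable ketone position C2, and the enolate undergoes Baker–Venkataraman-type O-to-C acyl transfer onto C3 to give the ring-contracted alpha'-hydroxy-1,3-diketone F2. TFA in CH2Cl2 then effects the classical cyclodehydration of an alpha'-hydroxy-1,3-diketone to the 3(2H)-furanone and, in the same flask, the events of step 21. The route is rejoined at 28.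

**2. Step 17.**
- What may go wrong: oligomerisation may outrun closure of the strained nine-membered ring. The phosphonate anion may lose silanolate (E1cB). The base may epimerise the alpha-silyloxy aldehyde at C6.
- Fallback (metathesis instead of carbonyl olefination): it sets out from aldehyde 21. Non-basic Takai–Lombardo methylenation (Zn, CH2Br2, TiCl4, THF/CH2Cl2, 0 °C) should give the C5 vinyl compound F3. Intermolecular Horner–Wadsworth–Emmons reaction with aqueous formaldehyde (K2CO3, THF, rt) turns the phosphonoacyl group into the 2-(silyloxymethyl)acrylate F4. Deallylation as in step 18 removes the competing terminal alkene and gives the diene acid F5. Ring-closing metathesis (second-generation Hoveyda–Grubbs catalyst, toluene, 80–110 °C, high dilution) between the C5 vinyl group and the acrylate methylene, again with Z geometry imposed by ring size, comes back to the route at acid 23.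

**3. Step 10.**
- What may go wrong: facial selectivity at C7 rests on a conformational bias of the dioxolane and may be poor. Equilibration of the allylindium geometry may erode the syn relation. The C8 hydroxyl may translactonise onto the dioxolanone before it is acylated.
- Fallback (isolated, configurationally defined allylboronate instead of a Barbier reagent): it sets out from 3. Acetylation (Ac2O, DMAP, CH2Cl2) gives the acetate F6. Borylation with allylic transposition (B2pin2, Pd2(dba)3, toluene, 50 °C) gives the primary allylboronate F7 with CH2Bpin cis to the dioxolane. Its allylboration of 8 runs through a closed chair transition state and is accelerated by the matched enantiomer of a BINOL-derived phosphoric acid as an external control element. After mild hydrolysis of the borate it delivers the same alcohol 15.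

## Further compounds

F1 | step 20 | nine-membered lactone methyl ketone (C10–C(=O)CH3) | C=C(C(=O)OC(C)(C)C)[C@H]1[C@H](O[Si](CC)(CC)CC)/C=C(/CO[Si](c2ccccc2)(c2ccccc2)C(C)(C)C)C(=O)O[C@](C)(C(C)=O)C[C@H]1OC(=O)CC(C)C
F2 | step 20 | ten-membered carbocyclic 1,3-diketone (C1, C3) with free C10–OH | C=C(C(=O)OC(C)(C)C)[C@H]1[C@H](O[Si](CC)(CC)CC)/C=C(/CO[Si](c2ccccc2)(c2ccccc2)C(C)(C)C)C(=O)CC(=O)[C@@](C)(O)C[C@H]1OC(=O)CC(C)C
F3 | step 17 | C5 vinyl analogue of 21 (phosphonoacyl ester retained, C4 epimers) | C=C(C(=O)OC(C)(C)C)[C@@H]([C@H](O[Si](CC)(CC)CC)C=C)[C@H](OC(=O)CC(C)C)C[C@](C)(OC(=O)C(CO[Si](c1ccccc1)(c1ccccc1)C(C)(C)C)P(=O)(OCC)OCC)C(=O)OCC=C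
F4 | step 17 | C10-O-[2-(TBDPS-oxymethyl)acryloyl] C5 vinyl allyl ester | C=C(C(=O)OC(C)(C)C)[C@@H]([C@H](O[Si](CC)(CC)CC)C=C)[C@H](OC(=O)CC(C)C)C[C@](C)(OC(=O)C(=C)CO[Si](c1ccccc1)(c1ccccc1)C(C)(C)C)C(=O)OCC=C
F5 | step 17 | diene C1 acid from F4 | C=C(C(=O)OC(C)(C)C)[C@@H]([C@H](O[Si](CC)(CC)CC)C=C)[C@H](OC(=O)CC(C)C)C[C@](C)(OC(=O)C(=C)CO[Si](c1ccccc1)(c1ccccc1)C(C)(C)C)C(=O)O
F6 | step 10 | acetate of 3 (carbinol epimers) | C=C(C(=O)OC(C)(C)C)C(OC(C)=O)[C@H]1COC(C)(C)O1
F7 | step 10 | pinacol allylboronate, CH2Bpin cis to the dioxolane | CC1(C)OB(C/C(C(=O)OC(C)(C)C)=C\[C@H]2COC(C)(C)O2)OC1(C)C
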